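**Retrosynthetic overview**
1. The target is the bis(benzyl ether) of the same ketone with the ethers cleaved last. No ring is formed in the route: the only ring, the benzene ring, is bought as 3,5-bis(benzyloxy)benzyl bromide.
2. Main disconnection at C8'–C9' (side chain numbered from benzylic C1'; C2' is the carbonyl carbon): two primary alkyl radicals of like polarity, each an acid minus CO2. C9'–C23' is palmitic acid and C1'–C8' plus arene is a 9-aryl-8-oxononanoic acid. Their N-hydroxyphthalimide esters are joined by Ni-electrocatalytic doubly decarboxylative coupling.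
3. Enabling feature: C8' and C9' are unbranched CH2 carbons of a stereocentre-free polymethylene chain. C8' is separated from the C2' carbonyl by the five methylenes C3'–C7' and from the benzene ring by eight atoms. A radical at C8' therefore has no 5- or 6-membered route to C2'=O, to the activated C3'–H and C1'–H bonds or to the ring, and C9' carries only an alkyl chain.
4. The keto acid is cut at C1'–C2': a benzylic zinc reagent is acylated with suberic acid half-ester chloride (Negishi acylation), then the ester is saponified.

Key step: step 5

Remark: the target has no stereocentre and no stereogenic double bond, so no step has to set configuration.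

**Step 1**
Reactants: 1 3,5-bis(benzyloxy)benzyl bromide; 2 methyl 8-chloro-8-oxooctanoate
Product: 4 methyl 9-[3,5-bis(benzyloxy)phenyl]-8-oxononanoate, via [3,5-bis(benzyloxy)benzyl]zinc bromide 3 (not isolated)
Conditions: activated Zn dust (1.5 equiv), THF, 0 °C; then 2, Pd(PPh3)4 (2 mol%), THF, 0 °C to rt
Reagents that add atoms: none
Why: Zinc should insert into the benzylic C–Br bond at 0 °C with little Wurtz coupling, and the benzylic zinc bromide should undergo Pd-catalysed Negishi acylation at the acid chloride only, being too mild to attack the methyl ester or the product ketone.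

**Step 2**
Reactants: 4 methyl 9-[3,5-bis(benzyloxy)phenyl]-8-oxononanoate
Product: 5 9-[3,5-bis(benzyloxy)phenyl]-8-oxononanoic acid
Conditions: LiOH·H2O (2 equiv), THF/MeOH/H2O, rt, N2 (degassed); then 1 M HCl
Reagents that add atoms: lithium hydroxide, [Li+].[OH-] (its oxygen becomes the acid OH)
Why: Saponification of the unhindered methyl ester should proceed at room temperature, with the benzyl ethers and the ketone stable to aqueous LiOH when air is excluded to prevent autoxidation of the α-aryl ketone enolate.

**Step 3**
Reactants: 5 9-[3,5-bis(benzyloxy)phenyl]-8-oxononanoic acid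
Product: 6 1,3-dioxoisoindolin-2-yl 9-[3,5-bis(benzyloxy)phenyl]-8-oxononanoate
Conditions: N-hydroxyphthalimide (1.1 equiv), DIC (1.1 equiv), DMAP (10 mol%), CH2Cl2, rt
Reagents that add atoms: N-hydroxyphthalimide, O=C1c2ccccc2C(=O)N1O
Why: In this Steglich-type carbodiimide esterification the activated acyl group should be intercepted by the acidic N–OH of N-hydroxyphthalimide to give the redox-active ester, leaving the ketone untouched.

**Step 4**
Reactants: 7 hexadecanoic acid (palmitic acid)
Product: 8 1,3-dioxoisoindolin-2-yl hexadecanoate
Conditions: N-hydroxyphthalimide (1.1 equiv), DIC (1.1 equiv), DMAP (10 mol%), CH2Cl2, rt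
Reagents that add atoms: N-hydroxyphthalimide, O=C1c2ccccc2C(=O)N1O
Why: The same Steglich-type esterification on an unfunctionalised fatty acid should give a crystalline redox-active ester.

**Step 5**
Reactants: 6 1,3-dioxoisoindolin-2-yl 9-[3,5-bis(benzyloxy)phenyl]-8-oxononanoate (1 equiv); 8 1,3-dioxoisoindolin-2-yl hexadecanoate (3 equiv)
Product: 9 1-[3,5-bis(benzyloxy)phenyl]tricosan-2-one
Conditions: NiCl2·6H2O (20 mol%), 2,2':6',2''-terpyridine (20 mol%), AgNO3 (0.3 equiv), NMP, Mg(+)/RVC(−), undivided cell, constant current, rt
Reagents that add atoms: none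
Why: Cathodically reduced Ni(terpyridine) should transfer an electron to each N-acyloxyphthalimide, whose radical anion loses phthalimide anion and CO2 to release the primary radicals at C8' (from 6) and C9' (from 8); one radical is held as an alkyl–Ni species, which captures the other, and the dialkyl–Ni(III) reductively eliminates the C8'–C9' bond. The closest known reaction type is the Ni-electrocatalytic doubly decarboxylative C(sp3)–C(sp3) cross-coupling of two redox-active esters, the reductive counterpart of a mixed Kolbe electrolysis, which has been applied to pairs of primary fatty-chain esters. No ring is closed and no stereocentre is formed. The step needs cross- over homo-coupling and radical capture by nickel ahead of H-shift or cyclisation: the first is secured by the threefold excess of the commodity ester 8 (its homodimer triacontane is a hydrocarbon that separates from the polar ketone on silica), the second by the substrate, since the C8' radical is five methylenes from C2'=O and has no 5- or 6-membered pathway to the carbonyl, to the activated C3'–H and C1'–H bonds or to the arene. The reductive medium should leave the ketone, the benzyl ethers and the electron-rich ring untouched, which an anodic Kolbe coupling would not guarantee.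

**Step 6**
Reactants: 9 1-[3,5-bis(benzyloxy)phenyl]tricosan-2-one
Product: 10 5-(2-oxotricosyl)benzene-1,3-diol [1-(3,5-dihydroxyphenyl)tricosan-2-one]
Conditions: H2 (1 atm), 10% Pd/C, THF/EtOH, rt
Reagents that add atoms: none
Why: Heterogeneous hydrogenolysis should cleave both aryl benzyl ethers, while the C2' ketone, which is aliphatic and not conjugated to the ring, should not be reduced at 1 atm and room temperature.

**Compound list**
1 | 3,5-bis(benzyloxy)benzyl bromide | BrCc1cc(OCc2ccccc2)cc(OCc2ccccc2)c1 | starting material
2 | methyl 8-chloro-8-oxooctanoate | COC(=O)CCCCCCC(=O)Cl | starting material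
3 | [3,5-bis(benzyloxy)benzyl]zinc bromide | Br[Zn]Cc1cc(OCc2ccccc2)cc(OCc2ccccc2)c1 | intermediate (not isolated)
4 | methyl 9-[3,5-bis(benzyloxy)phenyl]-8-oxononanoate | COC(=O)CCCCCCC(=O)Cc1cc(OCc2ccccc2)cc(OCc2ccccc2)c1 | intermediate
5 | 9-[3,5-bis(benzyloxy)phenyl]-8-oxononanoic acid | OC(=O)CCCCCCC(=O)Cc1cc(OCc2ccccc2)cc(OCc2ccccc2)c1 | intermediate
6 | 1,3-dioxoisoindolin-2-yl 9-[3,5-bis(benzyloxy)phenyl]-8-oxononanoate | O=C(CCCCCCC(=O)Cc1cc(OCc2ccccc2)cc(OCc2ccccc2)c1)ON1C(=O)c2ccccc2C1=O | intermediate
7 | hexadecanoic acid (palmitic acid) | CCCCCCCCCCCCCCCC(=O)O | starting material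
8 | 1,3-dioxoisoindolin-2-yl hexadecanoate | CCCCCCCCCCCCCCCC(=O)ON1C(=O)c2ccccc2C1=O | intermediate
9 | 1-[3,5-bis(benzyloxy)phenyl]tricosan-2-one | CCCCCCCCCCCCCCCCCCCCCC(=O)Cc1cc(OCc2ccccc2)cc(OCc2ccccc2)c1 | intermediate
10 | 5-(2-oxotricosyl)benzene-1,3-diol | CCCCCCCCCCCCCCCCCCCCCC(=O)Cc1cc(O)cc(O)c1 | target

**Step count:** 6 steps in total. The longest linear sequence is 5 steps (1, 2, 3, 5, 6).

**Steps most likely to fail**

Step 5. The two primary radicals may sort statistically, so that homocoupling of the limiting ester 6 or premature reduction of the C8' radical to the alkane outruns the cross-coupling. The fallback keeps the C8'–C9' union but makes it as an alkene. It sets out from the benzylic zinc bromide 3, which would be acylated under the conditions of step 1 with oct-7-enoyl chloride to give 1-[3,5-bis(benzyloxy)phenyl]non-8-en-2-one F1. Cross-metathesis of F1 with 1-hexadecene (4 equiv, second-generation Grubbs catalyst, CH2Cl2, 40 °C) should give (E)-1-[3,5-bis(benzyloxy)phenyl]tricos-8-en-2-one F2, whose E/Z composition is of no consequence. Hydrogenation of F2 over Pd/C (H2, THF/EtOH, rt) should saturate the C8'=C9' bond and cleave both benzyl ethers in one operation, so the fallback returns to the route at 10.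

Step 1. Wurtz-type homocoupling during zinc insertion into the benzylic bromide, or slow acyl transfer followed by protonation of the organozinc, may consume the arene fragment. The fallback reverses the polarity of the benzylic carbon and sets out from 1 used as an electrophile. Tosylmethyl isocyanide would first be mono-alkylated with methyl 7-bromoheptanoate (NaH, DMSO/Et2O, rt) to methyl 8-isocyano-8-(4-methylbenzenesulfonyl)octanoate F3. A second alkylation with 1 (NaH, DMSO/Et2O) should give methyl 9-[3,5-bis(benzyloxy)phenyl]-8-isocyano-8-(4-methylbenzenesulfonyl)nonanoate F4. Brief treatment of F4 with conc. HCl in Et2O/CH2Cl2 should hydrolyse the isocyano sulfone carbon to the ketone, returning to the route at 4.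

Step 6. Hydrogenolysis may stall because the waxy C23 ketone is poorly soluble and fouls the catalyst, and prolonged exposure may begin to reduce the ketone. The fallback replaces reductive cleavage by Lewis-acid dealkylation: from 9, BCl3 with pentamethylbenzene as benzyl-cation scavenger (CH2Cl2, −78 °C) should remove both benzyl groups without touching the ketone and return to the route at 10. No new compound is made on the way.

**Further compounds**
F1 | step 5 | 1-[3,5-bis(benzyloxy)phenyl]non-8-en-2-one | C=CCCCCCC(=O)Cc1cc(OCc2ccccc2)cc(OCc2ccccc2)c1
F2 | step 5 | (E)-1-[3,5-bis(benzyloxy)phenyl]tricos-8-en-2-one | CCCCCCCCCCCCCC/C=C/CCCCCC(=O)Cc1cc(OCc2ccccc2)cc(OCc2ccccc2)c1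
F3 | step 1 | methyl 8-isocyano-8-(4-methylbenzenesulfonyl)octanoate | COC(=O)CCCCCCC([N+]#[C-])S(=O)(=O)c1ccc(C)cc1
F4 | step 1 | methyl 9-[3,5-bis(benzyloxy)phenyl]-8-isocyano-8-(4-methylbenzenesulfonyl)nonanoate | COC(=O)CCCCCCC(Cc1cc(OCc2ccccc2)cc(OCc2ccccc2)c1)([N+]#[C-])S(=O)(=O)c1ccc(C)cc1
F0 | step 6 | none | none
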